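Everything rests on cutting ring B (C5–C10) at C7–C8 and C9–C10. The adjacent cis methyl groups on C8 and C9, with C9 quaternary and carrying the chain carbon C11, are the imprint of (E)-2-methylbut-2-enal; its catalytic asymmetric Diels–Alder reaction with a 1-silyloxybutadiene (C10, C5, C6, C7) therefore delivers ring B, both stereocentres and an oxygen at C10 in one operation. The precursors are simply the enal and the TBS dienol ether of crotonaldehyde. The C10 oxygen later becomes a vinyl triflate that receives C1–C4; a lactone Ireland–Claisen rearrangement then closes ring A (C1–C5, C10) and sets C4 and C5, and a B-alkyl Suzuki coupling completes the side chain.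

Key step: step 2

Numbering used throughout: ring A = C1–C5 and C10; ring B = C5–C10; side chain C11–C15 on C9; C19 = the carboxyl carbon on C4.

Assumption: enal 3 is taken to bind the (S)-configured oxazaborolidinium ion in the same way as 2-methylacrolein, so that the diene attacks the α-Re face (the (R)-catalyst would be used if the adduct proved antipodal); the configuration at C10 of adduct 4 is irrelevant because it is erased in step 5.

Step 1
Reactants: 1 (E)-but-2-enal (crotonaldehyde)
Product: 2 (E)-1-(tert-butyldimethylsilyloxy)buta-1,3-diene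
Conditions: TBSOTf, Et3N, Et2O, 0 °C → rt
Reagents that add atoms: tert-butyldimethylsilyl trifluoromethanesulfonate, CC(C)(C)[Si](C)(C)OS(=O)(=O)C(F)(F)F
Why: O-silylation of the enal and γ-deprotonation (silyl dienol ether formation) should give the conjugated (E)-dienol ether, while any (Z)-isomer cannot reach the s-cis geometry and stays inert in step 2.

Step 2
Reactants: 2 (E)-1-(tert-butyldimethylsilyloxy)buta-1,3-diene; 3 (E)-2-methylbut-2-enal (tiglic aldehyde)
Product: 4 (1S,2R,6R)-2-(tert-butyldimethylsilyloxy)-1,6-dimethylcyclohex-3-ene-1-carbaldehyde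
Conditions: (S)-3,3-diphenyl-1-(2-methylphenyl)tetrahydro-1H,3H-pyrrolo[1,2-c][1,3,2]oxazaborole (20 mol %), Tf2NH (17 mol %), 2 (3 equiv), CH2Cl2, −78 → −20 °C
Reagents that add atoms: none
Why: The N-protonated oxazaborolidine binds the formyl oxygen of s-trans 3 (supported by a formyl C–H···O contact) and lowers its LUMO, so that diene 2 adds in one concerted but asynchronous [4+2] step in which the C7–C8 bond leads and the C9–C10 bond follows. The closest known reaction type is the cationic-oxazaborolidine-catalysed Diels–Alder reaction of 2-substituted acroleins with silyloxy dienes. Ring B is closed by the intermolecular cycloaddition itself, four ring atoms (C10, C5, C6, C7) coming from the diene and two (C8, C9) from the enal. C9 is set by the catalyst, one geminal phenyl group of which shields the α-Si face so that the diene attacks the α-Re face; C8 follows from suprafacial addition to the (E)-olefin, which turns the cis methyl groups of 3 into the cis C8/C9 methyl groups; C10 follows from the endo position of the formyl group and is erased in step 5. The step needs regio- and enantiofacial selectivity: the 1-silyloxy group puts the largest diene coefficient on C7, which joins the β-carbon C8, and the two-point binding of the formyl group to the catalyst fixes the face. The TBS group is used instead of a trimethylsilyl group because it resists silyl transfer to the triflimide counter-ion, which would start an achiral background reaction.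

Step 3
Reactants: 4 (1S,2R,6R)-2-(tert-butyldimethylsilyloxy)-1,6-dimethylcyclohex-3-ene-1-carbaldehyde
Product: 5 tert-butyl{[(1R,5R,6S)-6-ethenyl-5,6-dimethylcyclohex-2-en-1-yl]oxy}dimethylsilane
Conditions: Ph3PCH3Br, KN(SiMe3)2, THF, 0 °C → rt
Reagents that add atoms: methyltriphenylphosphonium bromide, C[P+](c1ccccc1)(c1ccccc1)c1ccccc1.[Br-]
Why: Wittig methylenation of a non-enolisable aldehyde (quaternary α-carbon C9, so no epimerisation or elimination is possible) should give the C11=C12 vinyl group, which serves as a robust placeholder for the side chain.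

Step 4
Reactants: 5 tert-butyl{[(1R,5R,6S)-6-ethenyl-5,6-dimethylcyclohex-2-en-1-yl]oxy}dimethylsilane
Product: 6 (1R,5R,6S)-6-ethenyl-5,6-dimethylcyclohex-2-en-1-ol
Conditions: Bu4NF, THF, rt → 40 °C
Reagents that add atoms: none
Why: Fluoride-mediated desilylation of the secondary silyl ether should free the C10 allylic alcohol without touching the olefins.

Step 5
Reactants: 6 (1R,5R,6S)-6-ethenyl-5,6-dimethylcyclohex-2-en-1-ol
Product: 7 (5R,6S)-6-ethenyl-5,6-dimethylcyclohex-2-en-1-one
Conditions: Dess–Martin periodinane, CH2Cl2, 0 °C → rt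
Reagents that add atoms: none
Why: Dess–Martin oxidation of the allylic alcohol should give the C10 enone; C9 is quaternary, so the vinyl group cannot move into conjugation and both C10 epimers of 6 converge.

Step 6
Reactants: 7 (5R,6S)-6-ethenyl-5,6-dimethylcyclohex-2-en-1-one
Product: 9 (5R,6S)-6-ethenyl-5,6-dimethylcyclohex-1-en-1-yl trifluoromethanesulfonate, via lithium enolate 8 (not isolated)
Conditions: LiBH(s-Bu)3, THF, −78 °C; then PhNTf2, −78 → 0 °C
Reagents that add atoms: N-phenylbis(trifluoromethanesulfonimide), O=S(=O)(N(c1ccccc1)S(=O)(=O)C(F)(F)F)C(F)(F)F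
Why: Conjugate (1,4) hydride reduction of the β-unsubstituted cyclohexenone, whose carbonyl is shielded by the quaternary C9, should give only the C10=C5 enolate, which is trapped on oxygen as the enol triflate (conjugate reduction–enolate triflation).

Step 7
Reactants: 10 ethyl 2-methylpent-4-enoate (racemic)
Product: 12 ethyl 5-hydroxy-2-methylpentanoate, via alkylborane 11 (not isolated)
Conditions: 9-BBN, THF, 0 °C → rt; then H2O2, aq. NaOAc, 0 °C
Reagents that add atoms: hydrogen peroxide, OO
Why: Anti-Markovnikov hydroboration of the terminal olefin with 9-BBN followed by buffered oxidation should give the primary alcohol and leave the ester intact (hydroboration–oxidation).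

Step 8
Reactants: 12 ethyl 5-hydroxy-2-methylpentanoate
Product: 13 ethyl 2-methyl-5-oxopentanoate
Conditions: Dess–Martin periodinane, CH2Cl2, rt
Reagents that add atoms: none
Why: Dess–Martin oxidation of the primary alcohol should stop at the aldehyde, which becomes C1 while the ester carbon becomes C19.

Step 9
Reactants: 9 (5R,6S)-6-ethenyl-5,6-dimethylcyclohex-1-en-1-yl trifluoromethanesulfonate; 13 ethyl 2-methyl-5-oxopentanoate
Product: 14 ethyl 5-[(5R,6S)-6-ethenyl-5,6-dimethylcyclohex-1-en-1-yl]-5-hydroxy-2-methylpentanoate (mixture of C1 and C4 epimers)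
Conditions: CrCl2 (4 equiv), NiCl2 (2 mol %), DMF, rt; crude product used directly
Reagents that add atoms: none
Why: Nozaki–Hiyama–Kishi coupling, in which zerovalent nickel inserts into the C10–OTf bond and the alkenyl group is passed to trivalent chromium, should form the C1–C10 bond by addition to the aldehyde only, tolerating the ester and the olefins; the C1 epimers converge in step 10.

Step 10
Reactants: 14 ethyl 5-[(5R,6S)-6-ethenyl-5,6-dimethylcyclohex-1-en-1-yl]-5-hydroxy-2-methylpentanoate
Product: 15 ethyl 5-[(5R,6S)-6-ethenyl-5,6-dimethylcyclohex-1-en-1-yl]-2-methyl-5-oxopentanoate (C4 epimers)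
Conditions: Dess–Martin periodinane, CH2Cl2, 0 °C → rt
Reagents that add atoms: none
Why: Dess–Martin oxidation of the allylic alcohol should give the C1 enone and so remove the uncontrolled C1 centre before it is reset by reagent control.

Step 11
Reactants: 15 ethyl 5-[(5R,6S)-6-ethenyl-5,6-dimethylcyclohex-1-en-1-yl]-2-methyl-5-oxopentanoate
Product: 17 (6R)-6-[(5R,6S)-6-ethenyl-5,6-dimethylcyclohex-1-en-1-yl]-3-methyloxan-2-one (C4 epimers), via hydroxy ester 16 (not isolated)
Conditions: (S)-1-methyl-3,3-diphenyltetrahydro-1H,3H-pyrrolo[1,2-c][1,3,2]oxazaborole (20 mol %), catecholborane, PhMe, −78 °C; aq. NaOH wash; then PPTS (cat.), PhMe, 60 °C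
Reagents that add atoms: none
Why: Corey–Bakshi–Shibata reduction, in which the (S)-oxazaborolidine treats the bulky cyclohexenyl group as the large substituent (as acetophenone gives (R)-1-phenylethanol), should give the (1R)-carbinol; catecholborane at −78 °C spares the vinyl group, and the δ-hydroxy ester then closes to the six-membered lactone with loss of ethanol.

Step 12
Reactants: 17 (6R)-6-[(5R,6S)-6-ethenyl-5,6-dimethylcyclohex-1-en-1-yl]-3-methyloxan-2-one
Product: 21 (1S,5S,6R,8aR)-5-ethenyl-1,5,6-trimethyl-1,2,3,5,6,7,8,8a-octahydronaphthalene-1-carboxylic acid, via lithium lactone enolate 18 (not isolated), via silyl ketene acetal 19 (not isolated), via trimethylsilyl ester 20 (not isolated)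
Conditions: LiN(i-Pr)2, THF, −78 °C; Me3SiCl, Et3N, −78 → 0 °C; PhMe, 110 °C; then 1 M HCl, THF, rt
Reagents that add atoms: none
Why: Ireland–Claisen rearrangement in its ring-contracting lactone form, where the C2–C3 tether forces a boat-like transition state: C4 bonds to C5 on the face from which the C1–O bond leaves (anti to the C9 methyl), so (1R) is transferred to (5R), the ring-fixed ketene acetal geometry (C3 cis to the ring oxygen) places the carboxyl group cis to C6 and gives (4S), and the new C1=C10 olefin is locked in ring A; both C4 epimers of 17 give the same enolate.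

Step 13
Reactants: 21 (1S,5S,6R,8aR)-5-ethenyl-1,5,6-trimethyl-1,2,3,5,6,7,8,8a-octahydronaphthalene-1-carboxylic acid
Product: 22 methyl (1S,5S,6R,8aR)-5-ethenyl-1,5,6-trimethyl-1,2,3,5,6,7,8,8a-octahydronaphthalene-1-carboxylate
Conditions: MeI, K2CO3, DMF, rt
Reagents that add atoms: iodomethane, CI
Why: O-alkylation of the carboxylate (SN2 at iodomethane) should esterify the hindered tertiary acid without any attack at its carbonyl group.

Step 14
Reactants: 23 but-2-yn-1-ol
Product: 26 (E)-3-iodobut-2-en-1-ol, via aluminium alkoxide 24 (not isolated), via alkenylzirconocene 25 (not isolated)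
Conditions: i-Bu2AlH (1 equiv), THF, 0 °C; Cp2ZrCl2 and i-Bu2AlH (1.2 equiv each), THF, 0 °C → rt; then I2, −78 → 0 °C; aq. HCl
Reagents that add atoms: iodine, II
Why: Syn-hydrozirconation of the internal alkyne (as its aluminium alkoxide) should place zirconium on C3, remote from the oxygenated carbon, and iodinolysis of the C–Zr bond with retention gives the (E)-iodide that fixes the C13=C14 geometry (hydrozirconation–iodination).

Step 15
Reactants: 22 methyl (1S,5S,6R,8aR)-5-ethenyl-1,5,6-trimethyl-1,2,3,5,6,7,8,8a-octahydronaphthalene-1-carboxylate; 26 (E)-3-iodobut-2-en-1-ol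
Product: 28 methyl (1S,5S,6R,8aR)-5-[(3E)-5-hydroxy-3-methylpent-3-en-1-yl]-1,5,6-trimethyl-1,2,3,5,6,7,8,8a-octahydronaphthalene-1-carboxylate, via alkylborane 27 (not isolated)
Conditions: 9-BBN, THF, 0 → 50 °C; then 26, Pd(dppf)Cl2 (5 mol %), AsPh3, Cs2CO3, DMF/H2O, rt
Reagents that add atoms: none
Why: B-alkyl Suzuki–Miyaura coupling, in which 9-BBN hydroborates only the monosubstituted vinyl group (boron on C12) and the alkylborane couples with the alkenyl iodide with retention of geometry, should form the C12–C13 bond while the free hydroxyl, the trisubstituted ring olefin and the hindered ester are tolerated.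

Step 16
Reactants: 28 methyl (1S,5S,6R,8aR)-5-[(3E)-5-hydroxy-3-methylpent-3-en-1-yl]-1,5,6-trimethyl-1,2,3,5,6,7,8,8a-octahydronaphthalene-1-carboxylate
Product: 29 methyl (1S,5S,6R,8aR)-5-[(3E)-5-acetoxy-3-methylpent-3-en-1-yl]-1,5,6-trimethyl-1,2,3,5,6,7,8,8a-octahydronaphthalene-1-carboxylate (CNP0209995.1)
Conditions: Ac2O, Et3N, DMAP (cat.), CH2Cl2, 0 °C → rt
Reagents that add atoms: acetic anhydride, CC(=O)OC(C)=O
Why: DMAP-catalysed acylation of the primary allylic alcohol should give the acetate and thus the target, with no other nucleophilic site present.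

Compound list

1 | (E)-but-2-enal | C/C=C/C=O | starting material
2 | (E)-1-(tert-butyldimethylsilyloxy)buta-1,3-diene | C=C/C=C/O[Si](C)(C)C(C)(C)C | intermediate
3 | (E)-2-methylbut-2-enal | C/C=C(\C)C=O | starting material
4 | (1S,2R,6R)-2-(tert-butyldimethylsilyloxy)-1,6-dimethylcyclohex-3-ene-1-carbaldehyde | O=C[C@]1(C)[C@H](O[Si](C)(C)C(C)(C)C)C=CC[C@H]1C | intermediate
5 | tert-butyl{[(1R,5R,6S)-6-ethenyl-5,6-dimethylcyclohex-2-en-1-yl]oxy}dimethylsilane | C=C[C@]1(C)[C@H](O[Si](C)(C)C(C)(C)C)C=CC[C@H]1C | intermediate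
6 | (1R,5R,6S)-6-ethenyl-5,6-dimethylcyclohex-2-en-1-ol | C=C[C@]1(C)[C@H](O)C=CC[C@H]1C | intermediate
7 | (5R,6S)-6-ethenyl-5,6-dimethylcyclohex-2-en-1-one | C=C[C@]1(C)C(=O)C=CC[C@H]1C | intermediate
8 | lithium (5R,6S)-6-ethenyl-5,6-dimethylcyclohex-1-en-1-olate | [Li+].[O-]C1=CCC[C@@H](C)[C@]1(C)C=C | intermediate
9 | (5R,6S)-6-ethenyl-5,6-dimethylcyclohex-1-en-1-yl trifluoromethanesulfonate | FC(F)(F)S(=O)(=O)OC1=CCC[C@@H](C)[C@]1(C)C=C | intermediate
10 | ethyl 2-methylpent-4-enoate (racemic) | CCOC(=O)C(C)CC=C | starting material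
11 | ethyl 5-(9-borabicyclo[3.3.1]nonan-9-yl)-2-methylpentanoate | CCOC(=O)C(C)CCCB1C2CCCC1CCC2 | intermediate
12 | ethyl 5-hydroxy-2-methylpentanoate | CCOC(=O)C(C)CCCO | intermediate
13 | ethyl 2-methyl-5-oxopentanoate | CCOC(=O)C(C)CCC=O | intermediate
14 | ethyl 5-[(5R,6S)-6-ethenyl-5,6-dimethylcyclohex-1-en-1-yl]-5-hydroxy-2-methylpentanoate (C1 and C4 epimers) | CCOC(=O)C(C)CCC(O)C1=CCC[C@@H](C)[C@]1(C)C=C | intermediate
15 | ethyl 5-[(5R,6S)-6-ethenyl-5,6-dimethylcyclohex-1-en-1-yl]-2-methyl-5-oxopentanoate (C4 epimers) | CCOC(=O)C(C)CCC(=O)C1=CCC[C@@H](C)[C@]1(C)C=C | intermediate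
16 | ethyl (5R)-5-[(5R,6S)-6-ethenyl-5,6-dimethylcyclohex-1-en-1-yl]-5-hydroxy-2-methylpentanoate (C4 epimers) | CCOC(=O)C(C)CC[C@@H](O)C1=CCC[C@@H](C)[C@]1(C)C=C | intermediate
17 | (6R)-6-[(5R,6S)-6-ethenyl-5,6-dimethylcyclohex-1-en-1-yl]-3-methyloxan-2-one (C4 epimers) | CC1CC[C@@H](OC1=O)C2=CCC[C@@H](C)[C@]2(C)C=C | intermediate
18 | lithium (2R)-2-[(5R,6S)-6-ethenyl-5,6-dimethylcyclohex-1-en-1-yl]-5-methyl-3,4-dihydro-2H-pyran-6-olate | [Li+].[O-]C1=C(C)CC[C@@H](O1)C2=CCC[C@@H](C)[C@]2(C)C=C | intermediate
19 | {[(2R)-2-[(5R,6S)-6-ethenyl-5,6-dimethylcyclohex-1-en-1-yl]-5-methyl-3,4-dihydro-2H-pyran-6-yl]oxy}trimethylsilane | C[Si](C)(C)OC1=C(C)CC[C@@H](O1)C2=CCC[C@@H](C)[C@]2(C)C=C | intermediate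
20 | trimethylsilyl (1S,5S,6R,8aR)-5-ethenyl-1,5,6-trimethyl-1,2,3,5,6,7,8,8a-octahydronaphthalene-1-carboxylate | C[Si](C)(C)OC(=O)[C@@]1(C)CCC=C2[C@H]1CC[C@@H](C)[C@]2(C)C=C | intermediate
21 | (1S,5S,6R,8aR)-5-ethenyl-1,5,6-trimethyl-1,2,3,5,6,7,8,8a-octahydronaphthalene-1-carboxylic acid | OC(=O)[C@@]1(C)CCC=C2[C@H]1CC[C@@H](C)[C@]2(C)C=C | intermediate
22 | methyl (1S,5S,6R,8aR)-5-ethenyl-1,5,6-trimethyl-1,2,3,5,6,7,8,8a-octahydronaphthalene-1-carboxylate | COC(=O)[C@@]1(C)CCC=C2[C@H]1CC[C@@H](C)[C@]2(C)C=C | intermediate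
23 | but-2-yn-1-ol | CC#CCO | starting material
24 | (but-2-yn-1-yloxy)bis(2-methylpropyl)alumane | CC#CCO[Al](CC(C)C)CC(C)C | intermediate
25 | chlorobis(cyclopentadienyl)[(2E)-4-{[bis(2-methylpropyl)alumanyl]oxy}but-2-en-2-yl]zirconium | CC(C)C[Al](CC(C)C)OC/C=C(C)/[Zr](Cl)(C1C=CC=C1)C1C=CC=C1 | intermediate
26 | (E)-3-iodobut-2-en-1-ol | OC/C=C(C)/I | intermediate
27 | methyl (1S,5S,6R,8aR)-5-[2-(9-borabicyclo[3.3.1]nonan-9-yl)ethyl]-1,5,6-trimethyl-1,2,3,5,6,7,8,8a-octahydronaphthalene-1-carboxylate | COC(=O)[C@@]1(C)CCC=C2[C@H]1CC[C@@H](C)[C@]2(C)CCB3C4CCCC3CCC4 | intermediate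
28 | methyl (1S,5S,6R,8aR)-5-[(3E)-5-hydroxy-3-methylpent-3-en-1-yl]-1,5,6-trimethyl-1,2,3,5,6,7,8,8a-octahydronaphthalene-1-carboxylate | COC(=O)[C@@]1(C)CCC=C2[C@H]1CC[C@@H](C)[C@]2(C)CC/C(C)=C/CO | intermediate
29 | methyl (1S,5S,6R,8aR)-5-[(3E)-5-acetoxy-3-methylpent-3-en-1-yl]-1,5,6-trimethyl-1,2,3,5,6,7,8,8a-octahydronaphthalene-1-carboxylate | COC(=O)[C@@]1(C)CCC=C2[C@H]1CC[C@@H](C)[C@]2(C)CC/C(C)=C/COC(C)=O | target

Total step count: 16.
Longest linear sequence: 13 steps (steps 1–6, 9–13, 15 and 16). Steps 7–8 and step 14 make the two side fragments.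

Steps most likely to fail

Step 2. The β-methyl group slows the cycloaddition, so silyl transfer from the diene to the counter-ion, diene decomposition or an uncatalysed pathway may compete and erode the enantiofacial selectivity. The fallback moves the chirality from the catalyst to the diene and sets out from 1 and 3. The potassium dienolate of 1 (KOt-Bu, THF, −78 °C) would be O-acylated with (S)-O-methylmandeloyl chloride to give (1E)-buta-1,3-dien-1-yl (2S)-2-methoxy-2-phenylacetate F1. Its BF3·OEt2-promoted cycloaddition with 3 should give, by auxiliary-controlled face selection, (1R,5R,6S)-6-formyl-5,6-dimethylcyclohex-2-en-1-yl (2S)-2-methoxy-2-phenylacetate F2; the antipode of the auxiliary would be taken if the face sense proved opposite. Wittig methylenation (Ph3P=CH2, THF, −78 → 0 °C) would then give (1R,5R,6S)-6-ethenyl-5,6-dimethylcyclohex-2-en-1-yl (2S)-2-methoxy-2-phenylacetate F3. Saponification (LiOH, THF/H2O) brings the material back to the route at alcohol 6.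

Step 12. The congested boat-like transition state, which creates quaternary C4 next to C5, may be reached only at temperatures at which the lactone ketene acetal fragments or the face fidelity of the C–C bond formation is lost. The fallback builds ring A by a second cycloaddition and sets out from triflate 9. Stille coupling with tributyl(vinyl)stannane (Pd(PPh3)4, LiCl, THF, 60 °C) would give (5R,6S)-1,6-diethenyl-5,6-dimethylcyclohex-1-ene F4. Its EtAlCl2-promoted Diels–Alder reaction with methyl methacrylate forms C2–C3 and C4–C5 with the regiochemistry directed by the substituted diene terminus C5 and with the ester endo, and so returns directly to ester 22. The price is that the face of the diene is then chosen only by the C9 substituents, so the diastereomer from attack on the other face would have to be removed by chromatography.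

Step 11. Hydride delivery to the hindered enone may be slow and poorly face-selective if the catalyst and the neighbouring C9 centre are mismatched, and conjugate reduction may compete. The fallback sets the C1 centre during C–C bond formation instead, setting out from 9 and 13. An asymmetric Nozaki–Hiyama–Kishi coupling (CrCl2 with a chiral oxazoline–sulfonamide ligand, NiCl2 (cat.), Et3N, THF) would give hydroxy ester 16 directly, and the PPTS lactonisation then returns to the route at lactone 17. No new compound is needed.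

Further compounds

F1 | step 2 | (1E)-buta-1,3-dien-1-yl (2S)-2-methoxy-2-phenylacetate | C=C/C=C/OC(=O)[C@@H](OC)c1ccccc1
F2 | step 2 | (1R,5R,6S)-6-formyl-5,6-dimethylcyclohex-2-en-1-yl (2S)-2-methoxy-2-phenylacetate | O=C[C@]1(C)[C@H](OC(=O)[C@@H](OC)c2ccccc2)C=CC[C@H]1C
F3 | step 2 | (1R,5R,6S)-6-ethenyl-5,6-dimethylcyclohex-2-en-1-yl (2S)-2-methoxy-2-phenylacetate | C=C[C@]1(C)[C@H](OC(=O)[C@@H](OC)c2ccccc2)C=CC[C@H]1C
F4 | step 12 | (5R,6S)-1,6-diethenyl-5,6-dimethylcyclohex-1-ene | C=CC1=CCC[C@@H](C)[C@]1(C)C=C
F0 | step 11 | none | none
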